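You charge substrate and, beside it, acid at 0.100 of that amount, and you want the part of the substrate that has reacted and the pH at the end.

substrate 0.077 M; acid 7.70 mM; time 8.0 h

- part of the substrate that has reacted at 8.0 h
- pH of the solution at 8.0 h

    substrate + weak acid ⇌ idle adduct, settled at all times (K1 = 4.1 L mol⁻¹)
    weak acid → by-product carried off (k2 = 0.20 min⁻¹)
    weak acid ⇌ conjugate base + acid, settled at all times (K3 = 2.5 × 10⁻⁵ M)
    substrate → weak acid + target (k4 = 0.0032 min⁻¹)
    target → over-reaction product (k5 = 0.0037 min⁻¹)
    substrate + acid → weak acid + acid + target (k6 = 0.67 L mol⁻¹ min⁻¹)

- acid is the free proton; pH is minus the decimal logarithm of its molar concentration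
- what is said of weak acid includes idle adduct
- run time (flask): 8.0 h

The binding into idle adduct comes first. Its constant times the substrate charged is 0.32, so at the start adduct stands to free weak acid in that ratio. And free weak acid goes off as by-product with a half-life of 3.47 min, far shorter than the substrate's 3.6 h by plain conversion. So in my reckoning weak acid stays a small fraction of the charge, and I set the adduct aside. The ionisation of weak acid could add acid, but its constant 2.5 × 10⁻⁵ M lies far below the acid charged, so you can take the acid, and with it the pH, as charged.

Acid comes back unchanged from the step it helps, so substrate has two ways out, each at a steady rate per substrate (pseudo-first-order): plain conversion, and the acid-helped step, with a half-life of 2.2 h by itself at the concentrations as charged. So add the two rate constants, the second times the acid, and multiply by the run: that is the number of substrate lifetimes in the run, 4.01. The fraction left is e to the minus that number, 1.81%, so 98.2% has reacted.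

The forecast gives 98.2% and a pH of 2.11, holding that “the weak acid is barely ionised at that acidity”.

The flask gives 98.2% reacted and a pH of 2.11. Reacted does not mean target here: at 8.00 h the flask holds 27.2% of the charge as target and 71.0% as over-reaction product. Now take a neighbour flask charged with 0.0403 equiv of acid, the other charges and the time held. The same count gives it 2.53 lifetimes against the 4.01 of the first flask, so by that count 7.97% is left. That neighbour flask ended with 8.0% of its charged substrate still there, unbound, and 92.0% reacted.

The constants used here stand for no real mixture.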